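4 questions stand on these flasks, and each one turns on how much target is there after 4.0 min.

| flask | starting material | coupling partner | temperature | remark | time |
|---|---|---|---|---|---|
| zeta | 2 mM | 0.40 equiv | 15 °C | run made earlier |  |
| eta | 2 mM | 1.6 equiv | 37 °C | run made earlier |  |
| Tuesday's | 2.0 mM | 0.800 equiv | 5 °C |  | 4.0 min |
| Monday's | 2.0 mM | 0.800 equiv | 25 °C |  | 4.0 min |
| Thursday's | 2.0 mM | 0.800 equiv | 45 °C |  | 4.0 min |

zeta run (percent of the starting material charged)

| time / min | target / % | starting material / % |
|---|---|---|
| 0.200 | 3.4 | 96.9 |
| 0.667 | 16.8 | 82.5 |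
| 1.00 | 28.0 | 72.7 |
| 1.50 | 35.5 | 64.7 |
| 2.50 | 39.1 | 59.4 |
| 3.00 | 40.4 | 59.5 |

eta run (percent of the starting material charged)

| time / s | target / % | starting material / % |
|---|---|---|
| 10.0 | 65.5 | 35.1 |
| 12.0 | 74.6 | 26.2 |
| 25.0 | 96.1 | 3.2 |
| 40.0 | 99.3 | 0.2 |
| 60.0 | 100.0 | 0 |

(each reading ± 0.5 percentage points)

- the flask that comes out highest in amount of target, in percent of the starting material charged, or "all alike" when all lie within 1.5 percentage points (Tuesday's / Monday's / Thursday's / all alike)
- target at the end, in percent of the starting material charged, Tuesday's
- target at the end, in percent of the starting material charged, Monday's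
- target at the end, in percent of the starting material charged, Thursday's



A bench rule says that, with coupling partner under one equivalent, target stops at its equivalents, coupling partner being the limiting reagent. The zeta run fits it, with 40.4% of target on 0.40 equiv, which is 1.01 per equivalent. The eta run lies past the border of the rule: 100.0% on 1.6 equiv is 0.625 per equivalent, with starting material read at 0%. The new flasks stand under that border, so 0.800 equiv gives a ceiling on target of 80.0% in all three flasks.

Putting this first answer back in gives the rest of the starting material. In the zeta run the same subtraction gives 60.0%, against a last reading of 59.5%. For the new flasks it gives 20.0%.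

My own reckoning puts Monday's at 25 °C and Thursday's at 45 °C, both warmer than the zeta run at 15 °C, at the ceiling, but it is less sure of Tuesday's. The zeta run read 39.1% of target at 2.50 min, and 4.0 min is 1.60 times that, while Tuesday's runs colder at 5 °C against 15 °C.

The forecast names Thursday's, with 64% (55% to 71%) for Tuesday's, 79.7% for Monday's and 80% for Thursday's, adding “Thursday's is marginally highest”.

The flasks come out all alike: Tuesday's gives 79.1%, Monday's 80.0% and Thursday's 80.0%. The forecast's figure for Tuesday's lies 15 percentage points under the computed one. At 2.00 min, Tuesday's already held 72.0% of target. At 4.0 min it stands 0.90 points short of the ceiling of 80.0%, and after 40.0 min it holds 80.0%, with 20.0% of starting material beside the reckoned 20.0%.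

    starting material + coupling partner → target + by-product (k = 1.58 L mol⁻¹ s⁻¹, Ea = 44.0 kJ mol⁻¹)
    coupling partner ⇌ dormant form (K = 0.320, k = 0.0444 s⁻¹, Ea = 73.0 kJ mol⁻¹, ΔH = −62.0 kJ mol⁻¹)
    starting material + coupling partner + by-product → target + 2 by-product (k = 33300 L² mol⁻² s⁻¹, Ea = 11.0 kJ mol⁻¹)
    (constants at 5 °C)

A neighbour, the same flask as Monday's but with 0.200 equiv of coupling partner, has a ceiling of 20.0% and a reckoned rest of 80.0%. Computed, it gives 20.0% of target and 80% of starting material.

The readings are simulated with constants of no real substance.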